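## Structural features

The target 18 is a cyclopent-2-enone (prostanoid numbering: C9 ketone, C10=C11, quaternary C12, tertiary C8). It carries the methyl ester chain C1–C7 on C8 and the (2Z)-oct-2-enyl chain C13–C20 on C12. C12 (R) bears a tertiary allylic acetate and stands next to C8 (S); the two carbon chains are cis on the ring, and the C12 oxygen is trans to C7. The third stereocentre, C4 (S), is a secondary allylic acetate beside the (E)-C5=C6 double bond, too far from the ring for any relay of stereochemistry. Fragile points are C8–H (alpha to the ketone, epimerisable, and with a cis carbon chain on C12 not obviously in its thermodynamic configuration), the two allylic acetates, the skipped (Z)-olefin, and the C1 ester, which closes to a γ-lactone whenever the C4 oxygen is free. The real difficulty is the C8/C12 pair: an oxygenated quaternary centre beside an enolisable centre, to be set in relative and absolute terms. The key step exploits two features. C9–C10=C11–C12 is a cis-ene with oxygen on both ends, which is the carbon and oxidation pattern of a 2,5-disubstituted furan. The arrangement O12 trans to C7 with C13 cis to C7 is the signature of a conrotatory closure of a C8–C12 pentadienyl cation.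

## Logic of the disconnections

18 to 17. The acyl C–O bond of the C12 acetate is cut. The tertiary allylic acetate is the most hindered and most ionisable group, so it is put on last and kept out of every C–C bond-forming step. The precursor carries the free tertiary hydroxyl that the key step delivers. The forward step must acylate a hindered tertiary alcohol without base, because C8–H of 17 is alpha to the ketone.

17 to 13 (key). The ring bond C8–C12 and the C12–OH bond are cut; C9–C12 become the four carbons of a furan, and the C9 carbonyl oxygen becomes the furan oxygen. In one sentence: the ring of 17, with C8 and C12, is made by a catalyst-controlled 4π conrotatory closure of the furan 13. The ring, the enone, the quaternary carbinol and both ring stereocentres disappear; 13 is a flat furan whose only controlled stereocentre is C4. The forward step must ionise the furfuryl position and not the C4 allylic acetate, must close with the C12 hydroxyl and the C7 chain both outside the cation, and must take its absolute sense from a chiral counter-anion.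

13 to 8 and 9. The C4–C5 bond is cut. This joins the chain at the only place where a commercial four-carbon piece (9) can be used, and the same step sets C4 and the (E)-C5=C6 geometry. The forward step needs a chemoselective syn hydrometalation of the terminal alkyne of 8, ligand control of the aldehyde face, and acetylation of the alkoxide before it closes onto the C1 ester.

8 to 4 and 5. The C7–C8 bond is cut. A propargyl unit supplies C5–C7 with the alkyne needed above. The new C8 stereocentre need not be controlled, because the key step erases it; the acetate is both protecting group and leaving group.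

4 to 3, then to 1 and 2. The (Z)-C14=C15 olefin is taken back to an alkyne and the C13–C14 bond is cut. This gives a commercial chloromethylfuran aldehyde that already holds C8, C9–C12 and C13. The alkyne must be coupled to a reactive furfuryl chloride without touching the aldehyde and reduced to the (Z)-olefin before a second alkyne enters.

## Other disconnections considered

Alternative 1: the first that comes to mind. The C7–C8 bond is cut as an enolate alkylation. The kinetic lithium enolate (LiN(iPr)2) of (4S)-4-[(tert-butyldimethylsilyl)oxy]-4-[(2Z)-oct-2-en-1-yl]cyclopent-2-en-1-one A1 would be alkylated by methyl (4S,5E)-4-acetoxy-7-bromohept-5-enoate A2, anti to the silyloxy group, to give the silyl ether A3 of 17. The chosen plan is preferred on three grounds.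
- A1 and A2 each need their own enantioselective synthesis (about six and four steps), so the count is at least twice as high.
- C8 is controlled only by the size difference between a silyloxy group and a CH2 group on the neighbouring quaternary carbon.
- A3 is an enolisable ketone formed in the presence of its own enolate precursor, so proton transfer, epimerisation at C8 and double alkylation are built-in risks; the enolate must also prefer the bromide over two ester carbonyls of A2.

Alternative 2: the same C7–C8 bond is cut through oxygen, as a Claisen rearrangement. The dienyl ether A5, made from the enol of A1 and the C5 hydroxyl of methyl (4S,5S)-4-acetoxy-5-hydroxyhept-6-enoate A4, would rearrange through a chair transition state to A3. This would transfer the C5 configuration to C8, set the (E)-C5=C6 geometry, and be reinforced by the ring-face bias of C12. The stereochemical logic is better than in Alternative 1, but there is no reliable stoichiometric way to make A5. O-alkylation of the dienolate with a secondary allylic electrophile competes with C-alkylation and SN2′ attack. Acid-catalysed ketal exchange needs a large excess of one of two precious partners, and hot acid would epimerise A3. The plan still needs A1, and A4 carries a second stereocentre that is made only to be destroyed.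

Alternative 3: both ring C–O bonds (C9=O and C12–O) are cut. Singlet oxygen would add (4+2) to the cyclopentadiene A6 anti to its C8 substituent to give the endoperoxide A7. Kornblum–DeLaMare fragmentation (base removes the only bridgehead hydrogen, at C9) would then give 17 with the right regiochemistry and O12 trans to C7. The regio- and facial logic is attractive, but A6 is a 5-monosubstituted cyclopentadiene. Its [1,5]-hydrogen shifts are expected near or below room temperature and would move the C8 hydrogen around the ring, erasing both the stereocentre and the diene position. A6 would also have to be made as a single C8 enantiomer by chemistry no simpler than the target. The chosen plan reaches the same C9/C12 oxygen pattern from a furan, where it is stable, and creates C8 only in the bond-forming step.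

Key step: step 5

Assumption: the (R)-configured acid of step 5 is taken to favour the (8S,12R) sense of ring closure; if the sense of induction is the opposite, the (S)-acid is used with no other change.

## Steps

Step 1
Reactants: 1 5-(chloromethyl)furan-2-carbaldehyde; 2 hept-1-yne
Product: 3 5-(oct-2-yn-1-yl)furan-2-carbaldehyde
Conditions: CuI (10 mol %), Bu4NI (10 mol %), K2CO3, DMF, 23 °C
Reagents that add atoms: none
Why: Copper-acetylide alkylation of an activated (furfuryl) chloride, the reaction used for skipped enynes and diynes; the carbonate base is too weak to touch the non-enolisable aldehyde, and substitution at the primary furfuryl carbon gives the 1,4-relationship of furan and alkyne directly.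

Step 2
Reactants: 3 5-(oct-2-yn-1-yl)furan-2-carbaldehyde
Product: 4 5-[(2Z)-oct-2-en-1-yl]furan-2-carbaldehyde
Conditions: H2 (1 atm), Pd/CaCO3 poisoned with Pb(OAc)2, quinoline, EtOAc, 23 °C
Reagents that add atoms: none
Why: Lindlar semihydrogenation; syn delivery of hydrogen on the poisoned surface sets the (Z)-C14=C15 geometry, the aldehyde and the furan are not reduced, and doing it here leaves only one alkyne in the later hydroboration.

Step 3
Reactants: 4 5-[(2Z)-oct-2-en-1-yl]furan-2-carbaldehyde; 5 3-bromoprop-1-yne
Product: 8 1-{5-[(2Z)-oct-2-en-1-yl]furan-2-yl}but-3-yn-1-yl acetate (racemic), via propadienylzinc bromide 6 (not isolated), via bromozinc alkoxide 7 (not isolated)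
Conditions: Zn, THF, 0 °C; then Ac2O, DMAP (cat.), 0 → 23 °C
Reagents that add atoms: acetic anhydride, CC(=O)OC(C)=O
Why: Barbier propargylation; the allenylzinc 6 adds to the aldehyde through its γ-carbon (SE2′) to give the homopropargylic alkoxide 7, which is acetylated in the flask. The new C8 centre is racemic on purpose, since step 5 erases it.

Step 4
Reactants: 8 1-{5-[(2Z)-oct-2-en-1-yl]furan-2-yl}but-3-yn-1-yl acetate; 9 methyl 4-oxobutanoate
Product: 13 methyl (4S,5E)-4,8-bis(acetyloxy)-8-{5-[(2Z)-oct-2-en-1-yl]furan-2-yl}oct-5-enoate (both C8 epimers), via alkenyldicyclohexylborane 10 (not isolated), via alkenyl(methyl)zinc 11 (not isolated), via methylzinc alkoxide 12 (not isolated)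
Conditions: Cy2BH, toluene, 0 → 23 °C; Me2Zn, −78 °C; (+)-3-exo-morpholinoisoborneol (5 mol %), then 9, −20 → 0 °C; then Ac2O, 0 → 23 °C
Reagents that add atoms: acetic anhydride, CC(=O)OC(C)=O
Why: Syn hydroboration of the terminal alkyne (faster than reaction at the cis-disubstituted olefin or the esters) fixes (E)-C5=C6; boron-to-zinc exchange and amino-alcohol-catalysed alkenylzinc addition to the aldehyde form C4–C5. The (+)-ligand, the antipode of the one that directs attack to the Si face, should deliver the alkenyl group to the Re face and so give 4S; acetic anhydride traps alkoxide 12 before it can lactonise onto C1.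

Step 5
Reactants: 13 methyl (4S,5E)-4,8-bis(acetyloxy)-8-{5-[(2Z)-oct-2-en-1-yl]furan-2-yl}oct-5-enoate
Product: 17 methyl (4S,5E)-4-acetoxy-7-{(1S,5R)-5-hydroxy-5-[(2Z)-oct-2-en-1-yl]-2-oxocyclopent-3-en-1-yl}hept-5-enoate, via furfuryl cation 14 (not isolated), via hydroxydihydrofuran hemiketal 15 (not isolated), via dihydroxypentadienyl cation 16 (not isolated)
Conditions: (R)-3,3′-bis(2,4,6-triisopropylphenyl)-1,1′-binaphthyl-2,2′-diyl N-triflylphosphoramide (10 mol %), H2O (10 equiv), MeCN, 40 °C
Reagents that add atoms: water, O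
Why: Proposed new method: the closest known reactions are the acid-mediated Piancatelli rearrangement of 2-furylcarbinols (racemic, including 5-alkylfurans, which give 4-alkyl-4-hydroxy-5-substituted cyclopentenones) and its chiral-phosphoric-acid-catalysed aza variant with anilines; an enantioselective version with water on a 5-alkylfuryl alkyl carbinol ester is not established. The strong chiral acid ionises the furfuryl acetate of 13 to cation 14, water adds at the 5-position of the furan (C12) to give hemiketal 15, and ring opening gives the 1,4-dihydroxypentadienyl cation 16 as a contact ion pair with the chiral phosphoramide anion, hydrogen-bonded to both hydroxyls. Thermal 4π conrotatory electrocyclisation of 16 closes the cyclopentenone ring through the C8–C12 bond (the only ring formed; it is an electrocyclic closure and not an enolate aldol, so the enolendo restriction of Baldwin's rules does not apply), and loss of a proton from the resulting hydroxyallyl cation gives enone 17. Relative configuration: in 16 the C7 chain on C8 (syn to the former ring oxygen) and the hydroxyl on C12 (outward, as in the racemic reaction) both sit outside the U-shaped cation, so conrotation should place OH trans to C7 and the octenyl chain cis to C7, which is the target relationship. Absolute configuration: the sense of conrotation, that is the helicity of the ion pair, is imposed by the chiral anion and should override the remote C4 centre; C4 is untouched, and the C8 centre of 13 is erased in 14. Selectivity needed: furfuryl ionisation over ionisation of the C4 allylic acetate (secured by the far greater stabilisation of the 5-alkylfurfuryl cation), and capture of 14 by water over loss of a proton from C7 (secured by the excess of water and the moderate temperature).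

Step 6
Reactants: 17 methyl (4S,5E)-4-acetoxy-7-{(1S,5R)-5-hydroxy-5-[(2Z)-oct-2-en-1-yl]-2-oxocyclopent-3-en-1-yl}hept-5-enoate
Product: 18 methyl (4S,5E)-4-acetoxy-7-{(1S,5R)-5-acetoxy-5-[(2Z)-oct-2-en-1-yl]-2-oxocyclopent-3-en-1-yl}hept-5-enoate
Conditions: Ac2O, Sc(OTf)3 (2 mol %), MeCN, −20 → 0 °C
Reagents that add atoms: acetic anhydride, CC(=O)OC(C)=O
Why: Lewis-acid-catalysed acylation, which reaches tertiary alcohols at low temperature; no base is present, so C8 should not epimerise, and ionisation at C12 is disfavoured because the cation would be conjugated to the enone carbonyl. No stereocentre is formed.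

## Compound list

1 | 5-(chloromethyl)furan-2-carbaldehyde | ClCc1ccc(C=O)o1 | starting material
2 | hept-1-yne | CCCCCC#C | starting material
3 | 5-(oct-2-yn-1-yl)furan-2-carbaldehyde | CCCCCC#CCc1ccc(C=O)o1 | intermediate
4 | 5-[(2Z)-oct-2-en-1-yl]furan-2-carbaldehyde | CCCCC/C=C\Cc1ccc(C=O)o1 | intermediate
5 | 3-bromoprop-1-yne | BrCC#C | starting material
6 | propa-1,2-dien-1-ylzinc bromide | C=C=C[Zn]Br | intermediate
7 | bromozinc 1-{5-[(2Z)-oct-2-en-1-yl]furan-2-yl}but-3-yn-1-olate (racemic) | CCCCC/C=C\Cc1ccc(o1)C(CC#C)O[Zn]Br | intermediate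
8 | 1-{5-[(2Z)-oct-2-en-1-yl]furan-2-yl}but-3-yn-1-yl acetate (racemic) | CCCCC/C=C\Cc1ccc(o1)C(CC#C)OC(C)=O | intermediate
9 | methyl 4-oxobutanoate | COC(=O)CCC=O | starting material
10 | [(1E)-4-(acetyloxy)-4-{5-[(2Z)-oct-2-en-1-yl]furan-2-yl}but-1-en-1-yl]dicyclohexylborane | CCCCC/C=C\Cc1ccc(o1)C(OC(C)=O)C/C=C/B(C1CCCCC1)C1CCCCC1 | intermediate
11 | [(1E)-4-(acetyloxy)-4-{5-[(2Z)-oct-2-en-1-yl]furan-2-yl}but-1-en-1-yl](methyl)zinc | CCCCC/C=C\Cc1ccc(o1)C(OC(C)=O)C/C=C/[Zn]C | intermediate
12 | methylzinc alkoxide of methyl (4S,5E)-8-(acetyloxy)-4-hydroxy-8-{5-[(2Z)-oct-2-en-1-yl]furan-2-yl}oct-5-enoate | CCCCC/C=C\Cc1ccc(o1)C(OC(C)=O)C/C=C/[C@H](CCC(=O)OC)O[Zn]C | intermediate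
13 | methyl (4S,5E)-4,8-bis(acetyloxy)-8-{5-[(2Z)-oct-2-en-1-yl]furan-2-yl}oct-5-enoate (both C8 epimers) | CCCCC/C=C\Cc1ccc(o1)C(OC(C)=O)C/C=C/[C@H](CCC(=O)OC)OC(C)=O | intermediate
14 | furfuryl cation at C8 formed from 13 by loss of acetate | CCCCC/C=C\Cc1ccc(o1)[CH+]C/C=C/[C@H](CCC(=O)OC)OC(C)=O | intermediate
15 | 5-hydroxy-2-alkylidene-2,5-dihydrofuran hemiketal, the water adduct of 14 at C12 (C7 syn to the ring oxygen; C12 unassigned) | CCCCC/C=C\CC1(O)C=C/C(O1)=C/C/C=C/[C@H](CCC(=O)OC)OC(C)=O | intermediate
16 | 1,4-dihydroxypentadienyl cation over C8–C12 (O-protonated (8Z,10Z)-9-hydroxy-12-oxo triene) | CCCCC/C=C\CC(=[OH+])/C=C\C(O)=C\C/C=C/[C@H](CCC(=O)OC)OC(C)=O | intermediate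
17 | methyl (4S,5E)-4-acetoxy-7-{(1S,5R)-5-hydroxy-5-[(2Z)-oct-2-en-1-yl]-2-oxocyclopent-3-en-1-yl}hept-5-enoate | CCCCC/C=C\C[C@@]1(O)C=CC(=O)[C@H]1C/C=C/[C@H](CCC(=O)OC)OC(C)=O | intermediate
18 | methyl (4S,5E)-4-acetoxy-7-{(1S,5R)-5-acetoxy-5-[(2Z)-oct-2-en-1-yl]-2-oxocyclopent-3-en-1-yl}hept-5-enoate | CCCCC/C=C\C[C@@]1(OC(C)=O)C=CC(=O)[C@H]1C/C=C/[C@H](CCC(=O)OC)OC(C)=O | target

## Step count and risks

Total step count: 6. Longest linear sequence: 6 (steps 1–6 from 1; compounds 2, 5 and 9 enter as purchased reagents).

**Step 5 (key step, proposed new method).** Three things are most likely to go wrong: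
- the chiral anion may not control the sense of conrotation well enough (a background closure through ion pairs separated by water or acetic acid would give both ring configurations);
- the cation may lose a proton from C7 and drift into elimination and oligomerisation;
- the C4 allylic acetate may ionise slowly.

The fallback builds the ring stereocentres by known chemistry, in the order C12 then C8. It sets out from 3-bromoprop-1-yne 5 and returns to the route at 17. Zinc-mediated Barbier addition of 5 to commercial (4R)-4-[(tert-butyldimethylsilyl)oxy]cyclopent-2-en-1-one F1, anti to the silyloxy group, should give (1S,4R)-4-[(tert-butyldimethylsilyl)oxy]-1-(prop-2-yn-1-yl)cyclopent-2-en-1-ol F2. Its dianion (n-BuLi, 2.2 equiv, THF/DMPU) is alkylated at the acetylide carbon with 1-iodopentane to the oct-2-ynyl carbinol F3. Semihydrogenation (H2, Pd/CaCO3 poisoned with Pb(OAc)2) gives the (2Z)-octenyl carbinol F4, TBAF gives (1S,4R)-1-[(2Z)-oct-2-en-1-yl]cyclopent-2-ene-1,4-diol F5, and MnO2 gives (4S)-4-hydroxy-4-[(2Z)-oct-2-en-1-yl]cyclopent-2-en-1-one F6. C12 is now fixed by the chiral-pool silyl ether. Silylation (Et3SiOTf, 2,6-lutidine) gives the triethylsilyl ether F7. Kinetic deprotonation (LiN(iPr)2, THF, −78 °C) and alkylation with 5, anti to the silyloxy group, gives (4R,5S)-4-[(2Z)-oct-2-en-1-yl]-5-(prop-2-yn-1-yl)-4-[(triethylsilyl)oxy]cyclopent-2-en-1-one F8. F8 is taken through the hydroboration, zinc exchange, addition to 9 and acetylation of step 4 to the triethylsilyl ether F9 of 17, and HF·pyridine returns 17. This costs about ten steps in place of one.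

**Step 4.** Enantioselectivity may be eroded with this functionalised aliphatic aldehyde, methyl may transfer in competition with alkenyl, and alkoxide 12 may lactonise before it is acetylated. The fallback sets C4 by ketone reduction and not by C–C bond formation; it sets out from 8 and returns at 13. Hydrozirconation of 8 (Cp2Zr(H)Cl, CH2Cl2) gives the (E)-alkenylzirconocene chloride F10. Acylation with methyl 4-chloro-4-oxobutanoate (CuBr·SMe2 cat.) gives methyl (5E)-8-(acetyloxy)-8-{5-[(2Z)-oct-2-en-1-yl]furan-2-yl}-4-oxooct-5-enoate F11. Corey–Bakshi–Shibata reduction ((R)-Me-oxazaborolidine, catecholborane, −78 °C) gives methyl (4S,5E)-8-(acetyloxy)-4-hydroxy-8-{5-[(2Z)-oct-2-en-1-yl]furan-2-yl}oct-5-enoate F12, which is acetylated at once (Ac2O, pyridine) to 13.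

**Step 6.** The hindered tertiary allylic alcohol may acylate slowly, and under forcing conditions C8 may epimerise through the enol or the C12 oxygen may be lost by ionisation. The fallback removes the acidity of C8–H while the acetate is put on; it sets out from 17 and returns at 18. Luche reduction (NaBH4, CeCl3·7H2O, MeOH, −78 °C) gives the C9 alcohol, methyl (4S,5E)-4-acetoxy-7-{2,5-dihydroxy-5-[(2Z)-oct-2-en-1-yl]cyclopent-3-en-1-yl}hept-5-enoate F13 (C9 epimers; C8 and C12 as in 17). Selective silylation of the secondary hydroxyl (Et3SiCl, imidazole) gives the C9 triethylsilyl ether F14. Forcing acetylation (Ac2O, DMAP, Et3N, 40 °C) gives the C12 acetate F15, HF·pyridine gives the C9 alcohol F16, and Dess–Martin oxidation returns 18.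

**Step 1.** The furfuryl chloride may be consumed by solvolysis or self-condensation under the basic coupling conditions before the copper acetylide captures it. The fallback forms the same C13–C14 bond as an sp3–sp2 coupling with the (Z)-olefin already in place and so also replaces step 2; it sets out from 2 and returns at 4. Rhodium-catalysed trans-hydroboration of 2 ([Rh(cod)Cl]2, P(iPr)3, Et3N, pinacolborane) gives 2-[(1Z)-hept-1-en-1-yl]-4,4,5,5-tetramethyl-1,3,2-dioxaborolane F17. Suzuki–Miyaura coupling of F17 with 1 (Pd(PPh3)4, CsF, THF, 60 °C) gives 4 with retention of the olefin geometry.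

## Further compounds

F1 | step 5 | (4R)-4-[(tert-butyldimethylsilyl)oxy]cyclopent-2-en-1-one | O=C1C=C[C@H](O[Si](C)(C)C(C)(C)C)C1
F2 | step 5 | (1S,4R)-4-[(tert-butyldimethylsilyl)oxy]-1-(prop-2-yn-1-yl)cyclopent-2-en-1-ol | C#CC[C@@]1(O)C=C[C@H](O[Si](C)(C)C(C)(C)C)C1
F3 | step 5 | (1S,4R)-4-[(tert-butyldimethylsilyl)oxy]-1-(oct-2-yn-1-yl)cyclopent-2-en-1-ol | CCCCCC#CC[C@@]1(O)C=C[C@H](O[Si](C)(C)C(C)(C)C)C1
F4 | step 5 | (1S,4R)-4-[(tert-butyldimethylsilyl)oxy]-1-[(2Z)-oct-2-en-1-yl]cyclopent-2-en-1-ol | CCCCC/C=C\C[C@@]1(O)C=C[C@H](O[Si](C)(C)C(C)(C)C)C1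
F5 | step 5 | (1S,4R)-1-[(2Z)-oct-2-en-1-yl]cyclopent-2-ene-1,4-diol | CCCCC/C=C\C[C@@]1(O)C=C[C@H](O)C1
F6 | step 5 | (4S)-4-hydroxy-4-[(2Z)-oct-2-en-1-yl]cyclopent-2-en-1-one | CCCCC/C=C\C[C@@]1(O)C=CC(=O)C1
F7 | step 5 | (4S)-4-[(2Z)-oct-2-en-1-yl]-4-[(triethylsilyl)oxy]cyclopent-2-en-1-one | CCCCC/C=C\C[C@@]1(O[Si](CC)(CC)CC)C=CC(=O)C1
F8 | step 5 | (4R,5S)-4-[(2Z)-oct-2-en-1-yl]-5-(prop-2-yn-1-yl)-4-[(triethylsilyl)oxy]cyclopent-2-en-1-one | CCCCC/C=C\C[C@@]1(O[Si](CC)(CC)CC)C=CC(=O)[C@H]1CC#C
F9 | step 5 | methyl (4S,5E)-4-acetoxy-7-{(1S,5R)-5-[(2Z)-oct-2-en-1-yl]-2-oxo-5-[(triethylsilyl)oxy]cyclopent-3-en-1-yl}hept-5-enoate | CCCCC/C=C\C[C@@]1(O[Si](CC)(CC)CC)C=CC(=O)[C@H]1C/C=C/[C@H](CCC(=O)OC)OC(C)=O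
F10 | step 4 | chlorobis(cyclopentadienyl)[(1E)-4-(acetyloxy)-4-{5-[(2Z)-oct-2-en-1-yl]furan-2-yl}but-1-en-1-yl]zirconium | CCCCC/C=C\Cc1ccc(o1)C(OC(C)=O)C/C=C/[Zr](Cl)(C1C=CC=C1)C1C=CC=C1
F11 | step 4 | methyl (5E)-8-(acetyloxy)-8-{5-[(2Z)-oct-2-en-1-yl]furan-2-yl}-4-oxooct-5-enoate | CCCCC/C=C\Cc1ccc(o1)C(OC(C)=O)C/C=C/C(=O)CCC(=O)OC
F12 | step 4 | methyl (4S,5E)-8-(acetyloxy)-4-hydroxy-8-{5-[(2Z)-oct-2-en-1-yl]furan-2-yl}oct-5-enoate | CCCCC/C=C\Cc1ccc(o1)C(OC(C)=O)C/C=C/[C@H](CCC(=O)OC)O
F13 | step 6 | methyl (4S,5E)-4-acetoxy-7-{2,5-dihydroxy-5-[(2Z)-oct-2-en-1-yl]cyclopent-3-en-1-yl}hept-5-enoate (C9 epimers; C8 and C12 as in 17) | CCCCC/C=C\C[C@@]1(O)C=CC(O)[C@H]1C/C=C/[C@H](CCC(=O)OC)OC(C)=O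
F14 | step 6 | C9 triethylsilyl ether of F13 | CCCCC/C=C\C[C@@]1(O)C=CC(O[Si](CC)(CC)CC)[C@H]1C/C=C/[C@H](CCC(=O)OC)OC(C)=O
F15 | step 6 | C12 acetate of F14 | CCCCC/C=C\C[C@@]1(OC(C)=O)C=CC(O[Si](CC)(CC)CC)[C@H]1C/C=C/[C@H](CCC(=O)OC)OC(C)=O
F16 | step 6 | C9 alcohol of 18 (C9 epimers) | CCCCC/C=C\C[C@@]1(OC(C)=O)C=CC(O)[C@H]1C/C=C/[C@H](CCC(=O)OC)OC(C)=O
F17 | step 1 | 2-[(1Z)-hept-1-en-1-yl]-4,4,5,5-tetramethyl-1,3,2-dioxaborolane | CCCCC/C=C\B1OC(C)(C)C(C)(C)O1
A1 | alternative 1 | (4S)-4-[(tert-butyldimethylsilyl)oxy]-4-[(2Z)-oct-2-en-1-yl]cyclopent-2-en-1-one | CCCCC/C=C\C[C@@]1(O[Si](C)(C)C(C)(C)C)C=CC(=O)C1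
A2 | alternative 1 | methyl (4S,5E)-4-acetoxy-7-bromohept-5-enoate | BrC/C=C/[C@H](CCC(=O)OC)OC(C)=O
A3 | alternative 1 | methyl (4S,5E)-4-acetoxy-7-{(1S,5R)-5-[(tert-butyldimethylsilyl)oxy]-5-[(2Z)-oct-2-en-1-yl]-2-oxocyclopent-3-en-1-yl}hept-5-enoate | CCCCC/C=C\C[C@@]1(O[Si](C)(C)C(C)(C)C)C=CC(=O)[C@H]1C/C=C/[C@H](CCC(=O)OC)OC(C)=O
A4 | alternative 2 | methyl (4S,5S)-4-acetoxy-5-hydroxyhept-6-enoate | O[C@@H](C=C)[C@H](CCC(=O)OC)OC(C)=O
A5 | alternative 2 | methyl (4S,5S)-4-acetoxy-5-({(3R)-3-[(tert-butyldimethylsilyl)oxy]-3-[(2Z)-oct-2-en-1-yl]cyclopenta-1,4-dien-1-yl}oxy)hept-6-enoate | CCCCC/C=C\C[C@@]1(O[Si](C)(C)C(C)(C)C)C=CC(O[C@@H](C=C)[C@H](CCC(=O)OC)OC(C)=O)=C1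
A6 | alternative 3 | methyl (4S,5E)-4-acetoxy-7-{(1R)-2-[(2Z)-oct-2-en-1-yl]cyclopenta-2,4-dien-1-yl}hept-5-enoate | CCCCC/C=C\CC1=CC=C[C@H]1C/C=C/[C@H](CCC(=O)OC)OC(C)=O
A7 | alternative 3 | 2,3-dioxabicyclo[2.2.1]hept-5-ene endoperoxide of A6 (peroxide bridge across C9 and C12, anti to the C8 chain) | CCCCC/C=C\C[C@@]1(OO2)C=C[C@H]2[C@H]1C/C=C/[C@H](CCC(=O)OC)OC(C)=O
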